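**Retrosynthetic overview**
- Pestalone G ⇒ its bis-MOM ether ⇒ hydroxymethyl benzophenone ⇒ diaryl carbinol (two benzylic oxidations and one acid deprotection in the forward sense).
- Key C–C bond (ring A carbon to the carbinol carbon): intermolecular aldol-type addition of the bromomagnesium phenoxide of 2-bromo-4-chloro-5-methoxy-3-methylphenol, reacting as an aromatic enolate at its only free ortho carbon, to a fully substituted ring B benzaldehyde.
- Ring A fragment: orcinol monomethyl ether; Br is placed para to OMe (phenol masked as acetate), then Cl para to the free OH.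
- Ring B fragment: 3,5-dihydroxybenzaldehyde; MOM ethers, acetal, double bromination, then two bromine–lithium exchanges (prenyl, then the future formyl carbon carried as CH2OTBS).
- No ring is formed: both benzene rings are bought; ring A is prepared first, ring B second, then they are joined.

Assumption: the target has no stereocentre and no stereogenic double bond, so it is a single achiral compound and no enantioselective step is needed.

**Route**

Step 1
Reactants: 1 3-methoxy-5-methylphenol
Product: 2 3-methoxy-5-methylphenyl acetate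
Conditions: Ac2O, pyridine, 4-(dimethylamino)pyridine (cat.), CH2Cl2, 0 °C to rt
Reagents that add atoms: acetic anhydride, CC(=O)OC(C)=O
Why: O-acetylation (nucleophilic acyl substitution) turns the strongly activating phenol into a weakly donating ester so that the methoxy group alone steers the next halogenation.

Step 2
Reactants: 2 3-methoxy-5-methylphenyl acetate
Product: 3 2-bromo-5-methoxy-3-methylphenyl acetate
Conditions: NBS (1.05 equiv), MeCN, 0 °C to rt, dark
Reagents that add atoms: N-bromosuccinimide, O=C1CCC(=O)N1Br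
Why: Electrophilic aromatic bromination with NBS in MeCN goes para to the dominant methoxy donor, which here is the carbon between CH3 and OAc.

Step 3
Reactants: 3 2-bromo-5-methoxy-3-methylphenyl acetate
Product: 4 2-bromo-5-methoxy-3-methylphenol
Conditions: K2CO3 (cat.), MeOH, rt
Reagents that add atoms: none
Why: Base-catalysed transesterification (methanolysis of an aryl acetate) frees the phenol without touching the aryl bromide or the methyl ether.

Step 4
Reactants: 4 2-bromo-5-methoxy-3-methylphenol
Product: 5 2-bromo-4-chloro-5-methoxy-3-methylphenol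
Conditions: SO2Cl2 (1.0 equiv), CH2Cl2/Et2O, 0 °C
Reagents that add atoms: sulfuryl chloride, O=S(=O)(Cl)Cl
Why: Electrophilic aromatic chlorination is directed by the free phenol to its para carbon (between CH3 and OMe), leaving the crowded, less reactive carbon between the two oxygens free for the key step.

Step 5
Reactants: 6 3,5-dihydroxybenzaldehyde
Product: 7 3,5-bis(methoxymethoxy)benzaldehyde
Conditions: MOMCl, i-Pr2NEt, CH2Cl2, 0 °C to rt
Reagents that add atoms: chloromethyl methyl ether, COCCl
Why: Williamson-type O-alkylation gives MOM acetals that survive organolithium chemistry and are removable by mild acid at the end.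

Step 6
Reactants: 7 3,5-bis(methoxymethoxy)benzaldehyde
Product: 8 1-(dimethoxymethyl)-3,5-bis(methoxymethoxy)benzene
Conditions: HC(OMe)3, MeOH, pyridinium p-toluenesulfonate (cat.), rt; Et3N quench
Reagents that add atoms: trimethyl orthoformate, COC(OC)OC; methanol, CO
Why: Acid-catalysed acetalisation of the unhindered aldehyde masks it against n-BuLi under conditions too mild to cleave aryl MOM ethers.

Step 7
Reactants: 8 1-(dimethoxymethyl)-3,5-bis(methoxymethoxy)benzene
Product: 9 2,4-dibromo-3-(dimethoxymethyl)-1,5-bis(methoxymethoxy)benzene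
Conditions: NBS (2.05 equiv), MeCN, 0 °C to rt, dark
Reagents that add atoms: N-bromosuccinimide, O=C1CCC(=O)N1Br
Why: Twofold electrophilic aromatic bromination takes the two equivalent carbons that are each para to one OMOM and ortho to the other, the carbon between the two OMOM groups being the slowest site.

Step 8
Reactants: 9 2,4-dibromo-3-(dimethoxymethyl)-1,5-bis(methoxymethoxy)benzene
Product: 12 2-bromo-3-(dimethoxymethyl)-1,5-bis(methoxymethoxy)-4-(3-methylbut-2-en-1-yl)benzene, via aryllithium 10 (not isolated), via arylcopper 11 (not isolated)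
Conditions: n-BuLi (1.05 equiv), THF, −78 °C; CuBr·SMe2 (1.1 equiv), −78 to −40 °C; prenyl bromide, −78 to 0 °C
Reagents that add atoms: 1-bromo-3-methylbut-2-ene (prenyl bromide), CC(C)=CCBr
Why: Bromine–lithium exchange on one of two equivalent bromides, transmetalation to copper and SN2 allylic substitution at the unhindered primary terminus of prenyl bromide install the prenyl group.

Step 9
Reactants: 12 2-bromo-3-(dimethoxymethyl)-1,5-bis(methoxymethoxy)-4-(3-methylbut-2-en-1-yl)benzene
Product: 14 2-(dimethoxymethyl)-4,6-bis(methoxymethoxy)-3-(3-methylbut-2-en-1-yl)benzaldehyde, via aryllithium 13 (not isolated)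
Conditions: n-BuLi (1.1 equiv), THF, −78 °C; DMF, −78 to 0 °C; H2O
Reagents that add atoms: N,N-dimethylformamide, CN(C)C=O
Why: A second bromine–lithium exchange followed by Bouveault formylation with DMF introduces the future formyl carbon, the exchange being much faster at −78 °C than deprotonation of the prenyl CH2.

Step 10
Reactants: 14 2-(dimethoxymethyl)-4,6-bis(methoxymethoxy)-3-(3-methylbut-2-en-1-yl)benzaldehyde
Product: 15 [2-(dimethoxymethyl)-4,6-bis(methoxymethoxy)-3-(3-methylbut-2-en-1-yl)phenyl]methanol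
Conditions: NaBH4, MeOH/THF, 0 °C; basic work-up, used crude
Reagents that add atoms: none
Why: Hydride reduction of the aldehyde under basic conditions leaves the acetal, the MOM ethers and the alkene untouched.

Step 11
Reactants: 15 [2-(dimethoxymethyl)-4,6-bis(methoxymethoxy)-3-(3-methylbut-2-en-1-yl)phenyl]methanol
Product: 16 tert-butyl{[2-(dimethoxymethyl)-4,6-bis(methoxymethoxy)-3-(3-methylbut-2-en-1-yl)phenyl]methoxy}dimethylsilane
Conditions: TBSCl, imidazole, DMF, rt
Reagents that add atoms: tert-butyldimethylsilyl chloride, CC(C)(C)[Si](C)(C)Cl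
Why: Silylation of the primary benzylic alcohol blocks it, and stops it from closing onto the neighbouring acetal, through the coupling and the first oxidation.

Step 12
Reactants: 16 tert-butyl{[2-(dimethoxymethyl)-4,6-bis(methoxymethoxy)-3-(3-methylbut-2-en-1-yl)phenyl]methoxy}dimethylsilane
Product: 17 2-({[tert-butyl(dimethyl)silyl]oxy}methyl)-3,5-bis(methoxymethoxy)-6-(3-methylbut-2-en-1-yl)benzaldehyde
Conditions: pyridinium p-toluenesulfonate (cat.), acetone/H2O (10:1), rt
Reagents that add atoms: water, O
Why: Mild acid-catalysed acetal hydrolysis unmasks only the aldehyde because a dimethyl acetal is far more labile than aryl MOM ethers or a primary TBS ether.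

Step 13
Reactants: 5 2-bromo-4-chloro-5-methoxy-3-methylphenol; 17 2-({[tert-butyl(dimethyl)silyl]oxy}methyl)-3,5-bis(methoxymethoxy)-6-(3-methylbut-2-en-1-yl)benzaldehyde
Product: 19 rac-2-bromo-6-{[2-({[tert-butyl(dimethyl)silyl]oxy}methyl)-3,5-bis(methoxymethoxy)-6-(3-methylbut-2-en-1-yl)phenyl](hydroxy)methyl}-4-chloro-5-methoxy-3-methylphenol, via bromomagnesium phenoxide 18 (not isolated)
Conditions: 5 (1.3 equiv), EtMgBr (1.2 equiv), Et2O, 0 °C to rt; evaporate; 17 (1.0 equiv), toluene, rt to 60 °C; H2O work-up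
Reagents that add atoms: none
Why: Intermolecular aldol-type addition (Casiraghi ortho-hydroxyalkylation) in which the magnesium phenoxide reacts as an aromatic enolate through its only free ortho carbon with the magnesium-bound aldehyde in a six-membered chelate and then rearomatises, giving the carbinol centre as a racemate that is erased in step 14.

Step 14
Reactants: 19 rac-2-bromo-6-{[2-({[tert-butyl(dimethyl)silyl]oxy}methyl)-3,5-bis(methoxymethoxy)-6-(3-methylbut-2-en-1-yl)phenyl](hydroxy)methyl}-4-chloro-5-methoxy-3-methylphenol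
Product: 20 (3-bromo-5-chloro-2-hydroxy-6-methoxy-4-methylphenyl)[2-({[tert-butyl(dimethyl)silyl]oxy}methyl)-3,5-bis(methoxymethoxy)-6-(3-methylbut-2-en-1-yl)phenyl]methanone
Conditions: Dess–Martin periodinane, pyridine, CH2Cl2, 0 °C to rt
Reagents that add atoms: none
Why: Dess–Martin oxidation converts the hindered, doubly benzylic secondary alcohol into the benzophenone, which is stabilised by the hydrogen bond from the fully substituted ortho phenol, and removes the only stereocentre.

Step 15
Reactants: 20 (3-bromo-5-chloro-2-hydroxy-6-methoxy-4-methylphenyl)[2-({[tert-butyl(dimethyl)silyl]oxy}methyl)-3,5-bis(methoxymethoxy)-6-(3-methylbut-2-en-1-yl)phenyl]methanone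
Product: 21 (3-bromo-5-chloro-2-hydroxy-6-methoxy-4-methylphenyl)[2-(hydroxymethyl)-3,5-bis(methoxymethoxy)-6-(3-methylbut-2-en-1-yl)phenyl]methanone
Conditions: HF·pyridine, pyridine, THF, 0 °C to rt
Reagents that add atoms: none
Why: Fluoride-driven Si–O cleavage in pyridine-buffered medium frees the primary alcohol without affecting the MOM ethers or the prenyl group.

Step 16
Reactants: 21 (3-bromo-5-chloro-2-hydroxy-6-methoxy-4-methylphenyl)[2-(hydroxymethyl)-3,5-bis(methoxymethoxy)-6-(3-methylbut-2-en-1-yl)phenyl]methanone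
Product: 22 2-(3-bromo-5-chloro-2-hydroxy-6-methoxy-4-methylbenzoyl)-4,6-bis(methoxymethoxy)-3-(3-methylbut-2-en-1-yl)benzaldehyde
Conditions: activated MnO2 (excess), CH2Cl2, rt
Reagents that add atoms: none
Why: MnO2 selectively oxidises the electron-rich benzylic alcohol to the aldehyde under neutral conditions, avoiding the base-induced lactone formation that ortho-formyl benzophenones of this type undergo.

Step 17
Reactants: 22 2-(3-bromo-5-chloro-2-hydroxy-6-methoxy-4-methylbenzoyl)-4,6-bis(methoxymethoxy)-3-(3-methylbut-2-en-1-yl)benzaldehyde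
Product: 23 Pestalone G
Conditions: 3 M HCl (aq.)/THF (1:3), 40 °C
Reagents that add atoms: none
Why: Acid-catalysed hydrolysis of the two MOM acetals in aqueous THF (no alcohol, so the aldehyde is not acetalised) releases both ring B phenols at a temperature too low for chroman formation from the ortho-prenyl phenol.

**Compound list**

1 | 3-methoxy-5-methylphenol (orcinol monomethyl ether) | COc1cc(C)cc(O)c1 | starting material
2 | 3-methoxy-5-methylphenyl acetate | COc1cc(C)cc(OC(C)=O)c1 | intermediate
3 | 2-bromo-5-methoxy-3-methylphenyl acetate | COc1cc(C)c(Br)c(OC(C)=O)c1 | intermediate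
4 | 2-bromo-5-methoxy-3-methylphenol | COc1cc(C)c(Br)c(O)c1 | intermediate
5 | 2-bromo-4-chloro-5-methoxy-3-methylphenol | COc1cc(O)c(Br)c(C)c1Cl | intermediate
6 | 3,5-dihydroxybenzaldehyde | O=Cc1cc(O)cc(O)c1 | starting material
7 | 3,5-bis(methoxymethoxy)benzaldehyde | COCOc1cc(C=O)cc(OCOC)c1 | intermediate
8 | 1-(dimethoxymethyl)-3,5-bis(methoxymethoxy)benzene | COCOc1cc(OCOC)cc(c1)C(OC)OC | intermediate
9 | 2,4-dibromo-3-(dimethoxymethyl)-1,5-bis(methoxymethoxy)benzene | COCOc1cc(OCOC)c(Br)c(C(OC)OC)c1Br | intermediate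
10 | [3-bromo-2-(dimethoxymethyl)-4,6-bis(methoxymethoxy)phenyl]lithium | [Li]c1c(OCOC)cc(OCOC)c(Br)c1C(OC)OC | intermediate
11 | [3-bromo-2-(dimethoxymethyl)-4,6-bis(methoxymethoxy)phenyl]copper | [Cu]c1c(OCOC)cc(OCOC)c(Br)c1C(OC)OC | intermediate
12 | 2-bromo-3-(dimethoxymethyl)-1,5-bis(methoxymethoxy)-4-(3-methylbut-2-en-1-yl)benzene | COCOc1cc(OCOC)c(CC=C(C)C)c(C(OC)OC)c1Br | intermediate
13 | [2-(dimethoxymethyl)-4,6-bis(methoxymethoxy)-3-(3-methylbut-2-en-1-yl)phenyl]lithium | [Li]c1c(OCOC)cc(OCOC)c(CC=C(C)C)c1C(OC)OC | intermediate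
14 | 2-(dimethoxymethyl)-4,6-bis(methoxymethoxy)-3-(3-methylbut-2-en-1-yl)benzaldehyde | O=Cc1c(OCOC)cc(OCOC)c(CC=C(C)C)c1C(OC)OC | intermediate
15 | [2-(dimethoxymethyl)-4,6-bis(methoxymethoxy)-3-(3-methylbut-2-en-1-yl)phenyl]methanol | OCc1c(OCOC)cc(OCOC)c(CC=C(C)C)c1C(OC)OC | intermediate
16 | tert-butyl{[2-(dimethoxymethyl)-4,6-bis(methoxymethoxy)-3-(3-methylbut-2-en-1-yl)phenyl]methoxy}dimethylsilane | CC(C)(C)[Si](C)(C)OCc1c(OCOC)cc(OCOC)c(CC=C(C)C)c1C(OC)OC | intermediate
17 | 2-({[tert-butyl(dimethyl)silyl]oxy}methyl)-3,5-bis(methoxymethoxy)-6-(3-methylbut-2-en-1-yl)benzaldehyde | CC(C)(C)[Si](C)(C)OCc1c(OCOC)cc(OCOC)c(CC=C(C)C)c1C=O | intermediate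
18 | bromomagnesium 2-bromo-4-chloro-5-methoxy-3-methylphenoxide | COc1cc(O[Mg]Br)c(Br)c(C)c1Cl | intermediate
19 | rac-2-bromo-6-{[2-({[tert-butyl(dimethyl)silyl]oxy}methyl)-3,5-bis(methoxymethoxy)-6-(3-methylbut-2-en-1-yl)phenyl](hydroxy)methyl}-4-chloro-5-methoxy-3-methylphenol (racemic carbinol) | COc1c(Cl)c(C)c(Br)c(O)c1C(O)c1c(CO[Si](C)(C)C(C)(C)C)c(OCOC)cc(OCOC)c1CC=C(C)C | intermediate
20 | (3-bromo-5-chloro-2-hydroxy-6-methoxy-4-methylphenyl)[2-({[tert-butyl(dimethyl)silyl]oxy}methyl)-3,5-bis(methoxymethoxy)-6-(3-methylbut-2-en-1-yl)phenyl]methanone | COc1c(Cl)c(C)c(Br)c(O)c1C(=O)c1c(CO[Si](C)(C)C(C)(C)C)c(OCOC)cc(OCOC)c1CC=C(C)C | intermediate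
21 | (3-bromo-5-chloro-2-hydroxy-6-methoxy-4-methylphenyl)[2-(hydroxymethyl)-3,5-bis(methoxymethoxy)-6-(3-methylbut-2-en-1-yl)phenyl]methanone | COc1c(Cl)c(C)c(Br)c(O)c1C(=O)c1c(CO)c(OCOC)cc(OCOC)c1CC=C(C)C | intermediate
22 | 2-(3-bromo-5-chloro-2-hydroxy-6-methoxy-4-methylbenzoyl)-4,6-bis(methoxymethoxy)-3-(3-methylbut-2-en-1-yl)benzaldehyde | COc1c(Cl)c(C)c(Br)c(O)c1C(=O)c1c(C=O)c(OCOC)cc(OCOC)c1CC=C(C)C | intermediate
23 | Pestalone G, 2-(3-bromo-5-chloro-2-hydroxy-6-methoxy-4-methylbenzoyl)-4,6-dihydroxy-3-(3-methylbut-2-en-1-yl)benzaldehyde (achiral) | COc1c(Cl)c(C)c(Br)c(O)c1C(=O)c1c(C=O)c(O)cc(O)c1CC=C(C)C | target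

**Totals**

Total step count: 17 (ring A fragment: steps 1–4; ring B fragment: steps 5–12; union and endgame: steps 13–17).
Longest linear sequence: 13 steps (6 to 23 through steps 5–17).

**Three steps most likely to fail**

Step 13. The phenoxide addition joins two heavily ortho-substituted partners and may stall or give little conversion. The fallback sets out from 5 and comes back at 19. Iodination of 5 at its only free ring carbon (N-iodosuccinimide, TsOH·H2O (cat.), MeCN, rt) gives 2-bromo-4-chloro-6-iodo-5-methoxy-3-methylphenol F1. Deprotonation with MeMgCl (1.0 equiv) in THF containing LiCl at −20 °C, then selective iodine–magnesium exchange with i-PrMgCl (1.1 equiv; the aryl bromide and chloride are not exchanged), gives chloromagnesium 2-bromo-4-chloro-6-(chloromagnesio)-5-methoxy-3-methylphenoxide F2. This discrete aryl Grignard reagent adds 1,2 to aldehyde 17 and aqueous work-up delivers carbinol 19, so the bond is made by aryl-metal addition instead of by the phenoxide acting as an enolate.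

Step 8. Mono-exchange followed by copper-mediated prenylation can give some SN2′ (1,1-dimethylallyl) product or incomplete transfer. The fallback sets out from 9 and comes back at 12. The same aryllithium 10 and arylcopper 11 are trapped with allyl bromide, whose two termini are equivalent, to give 2-bromo-3-(dimethoxymethyl)-1,5-bis(methoxymethoxy)-4-(prop-2-en-1-yl)benzene F3. Olefin cross-metathesis of this allyl arene with excess 2-methylbut-2-ene and second-generation Grubbs catalyst (H2IMes)(PCy3)Cl2Ru=CHPh in CH2Cl2 at 40 °C then builds the prenyl group and gives 12.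

Step 17. Aqueous acid may close the ortho-prenyl phenol to a chroman or degrade the sensitive ortho-formyl benzophenone. The fallback sets out from 22 and comes back at 23. Treatment with TMSOTf and 2,2′-bipyridyl in CH2Cl2 at 0 °C to rt converts both aryl MOM ethers, and the free ring A phenol, into trimethylsilyl ethers without any Brønsted acid, giving 2-{3-bromo-5-chloro-6-methoxy-4-methyl-2-[(trimethylsilyl)oxy]benzoyl}-3-(3-methylbut-2-en-1-yl)-4,6-bis[(trimethylsilyl)oxy]benzaldehyde F4. Stirring this silyl ether with water in THF at rt and neutral pH hydrolyses the three aryl silyl ethers and gives 23.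

**Further compounds**

F1 | step 13 | 2-bromo-4-chloro-6-iodo-5-methoxy-3-methylphenol | COc1c(I)c(O)c(Br)c(C)c1Cl
F2 | step 13 | chloromagnesium 2-bromo-4-chloro-6-(chloromagnesio)-5-methoxy-3-methylphenoxide | COc1c([Mg]Cl)c(O[Mg]Cl)c(Br)c(C)c1Cl
F3 | step 8 | 2-bromo-3-(dimethoxymethyl)-1,5-bis(methoxymethoxy)-4-(prop-2-en-1-yl)benzene | COCOc1cc(OCOC)c(CC=C)c(C(OC)OC)c1Br
F4 | step 17 | 2-{3-bromo-5-chloro-6-methoxy-4-methyl-2-[(trimethylsilyl)oxy]benzoyl}-3-(3-methylbut-2-en-1-yl)-4,6-bis[(trimethylsilyl)oxy]benzaldehyde | COc1c(Cl)c(C)c(Br)c(O[Si](C)(C)C)c1C(=O)c1c(C=O)c(O[Si](C)(C)C)cc(O[Si](C)(C)C)c1CC=C(C)C
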